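| setting | south-west | south | east | flask |
|---|---|---|---|---|
| starting material | 0.28 mM | 0.44 mM | 0.20 mM | 0.20 mM |
| reagent | 0.30 mM | 0.30 mM | 0.30 mM | 0.300 mM |
| second substrate | 0.10 mM | 0.10 mM | 0.10 mM | 0.100 mM |
| third substrate | 0.20 mM | 0.20 mM | 0.40 mM | 0.200 mM |
| protic impurity | 0.10 mM | 0.10 mM | 0.10 mM | 0.100 mM |
| remark | run made earlier | run made earlier | run made earlier |  |
| time |  |  |  | 20 min |

- south-west (time / min: target / %, starting material / %): 0.250: 42.0, 54.3; 0.500: 45.5, 45.7; 1.00: 39.2, 41.3; 2.50: 19.9, 40.4; 5.00: 7.9, 40.5; 12.0: 4.4, 40.6; 25.0: 4.3, 39.7
- south (time / min: target / %, starting material / %): 0.250: 36.5, 60.8; 0.500: 35.2, 55.4; 1.00: 28.9, 54.8; 2.50: 15.4, 54.5; 5.00: 5.8, 55.2; 12.0: 2.7, 54.6; 25.0: 2.8, 53.8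
- east (time / min: target / %, starting material / %): 0.250: 39.7, 57.7; 0.833: 35.8, 48.5; 2.50: 17.0, 47.4; 8.00: 3.1, 48.0; 25.0: 2.7, 48.2

(standard deviation of a reading: 0.5 percentage points)

- time, not beyond 20 min, at which the flask holds most target
- the amount of target, in percent of the starting material charged, at that time



- I took it that each reagent molecule spent takes one substrate molecule with it, so I counted the reagent against the sum of the substrates.
- The bench rule says that reagent in excess over the starting material finishes it, and the flask has 1.50 equivalents, so that rule promised full conversion.
- The rule failed in the south-west run: reagent stood in excess there at 1.07 equivalents, yet the reading at 25.0 min still showed 39.7% of the starting material.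
- The border lies in τ, the reagent charge over the summed charges of starting material, second substrate and third substrate, which counts reagent turnovers per substrate molecule; in the south-west run τ was 0.517, below one, so on my count the reagent there was the limiting reagent and could not serve every substrate molecule.
- I defined the weight g as final conversion divided by τ; the last readings gave 1.17 for the south-west run, 1.14 for the south run and 1.21 for the east run, with a mean of 1.17.
- For the flask τ is 0.600, so I reckoned a final conversion gτ of 70.3%; this estimate speaks of the starting material converted and gives no peak of target.
- The forecast gave 53% at 0.4 min, on the ground that “The peak comes at about 0.3–0.5 min and holds about 78–80% of the converted material”.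
- The flask reached 50.3% at 0.514 min, later than the forecast time, with the amount within the tolerance.

    second substrate + reagent → second product (k = 162 M⁻¹ s⁻¹)
    starting material + reagent → target (k = 268 M⁻¹ s⁻¹)
    third substrate + reagent → third product (k = 196 M⁻¹ s⁻¹)
    third substrate + protic impurity → quenched substrate (k = 39.9 M⁻¹ s⁻¹)
    target ⇌ isomer of the product (K = 15.0, k = 0.00848 s⁻¹)

- At 0.124 min the flask made target 9.54 times faster than it used it up, and the half-life of reagent by the target step at that moment, 0.33 min, was shorter than the 1.4 min of target by its forward step to the isomer of the product. At the best time reagent stood at 13.3% of its charge, and by 20 min target had fallen to 4.34%. The flask had converted 69.5% of its starting material by 20.0 min, against the count's 70.3%. With 0.34 mM of starting material, τ is 0.469 and gτ is 54.9%, and that neighbouring flask had converted 53.2% by 20.0 min.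

The readings are simulated with constants of no real substance, noise included.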